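**Plan**

- Ring B carries three contiguous oxygens at C3', C4' and C5', only the C3' one being a free hydroxyl, with CH at C2' and C6'. A 2,3-dimethoxycyclobutenone maps onto this: its carbonyl carbon becomes C3'–OH, its two enol ether carbons become C4' and C5', and its ring CH becomes C6'.
- Retrosynthetic cuts, in order: C2'–C3' (ring B opened to a 4-(1-chromonylvinyl)cyclobutenone); C1'–C6' (alkenyltin plus 4-chlorocyclobutenone); C1'–C2' (alkyne from a chromone-2-carbaldehyde); C2–C3 and O1–C2 (ring C); the aryl–acetyl bond of ring A.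
- Forward, ring A/C half: 1,2,3,4-tetramethoxybenzene is taken to the o-hydroxyacetophenone, ring C is closed by Claisen condensation and cyclodehydration, the 5-O-methyl group is cleaved, and the aldehyde is turned into the alkyne and then the internal alkenylstannane.
- Forward, ring B half and union: dimethyl squarate is reduced and chlorinated, the halves are joined by Stille coupling, and ring B is closed last by thermal ring expansion, which should give the target with no further step.
- Stereochemistry: the target has no stereocentre; the ring CH of 14, 15 and 16 is racemic and is erased in the last step.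

Key step: step 10

Remark: flavone numbering is used (O1, C2–C8a, ring B primed). Aldehydes 9 and 10 are drawn as free aldehydes, although such electron-poor aldehydes may be handled partly as hydrates.

**Route**

Step 1
Reactants: 1 1,2,3,4-tetramethoxybenzene
Product: 4 2,3,4,5-tetramethoxyphenol, via aryllithium 2 (not isolated), via dimethyl arylboronate 3 (not isolated)
Conditions: n-BuLi, TMEDA, THF, 0 °C; B(OMe)3, −78 °C → rt; AcOH, 30% aq. H2O2, 0 °C → rt
Reagents that add atoms: hydrogen peroxide, OO (hydroxyl oxygen of 4); n-butyllithium, [Li]CCCC (lithium of 2 only); trimethyl borate, COB(OC)OC (boron and two methoxy groups of 3 only)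
Why: Methoxy-directed ortho-lithiation at the only kind of free ring position, borylation, and oxidative aryl shift from boron to oxygen (lithiation–borylation–oxidation) should give the phenol regiospecifically.

Step 2
Reactants: 4 2,3,4,5-tetramethoxyphenol
Product: 5 1-(2-hydroxy-3,4,5,6-tetramethoxyphenyl)ethan-1-one
Conditions: AcOH, BF3·OEt2, 90 °C; aq. work-up
Reagents that add atoms: acetic acid, CC(=O)O
Why: BF3-mediated Fries-type C-acetylation of an electron-rich phenol can only take place at the single unsubstituted ring carbon, which lies ortho to the hydroxyl, so the o-hydroxyacetophenone should form as one regioisomer.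

Step 3
Reactants: 5 1-(2-hydroxy-3,4,5,6-tetramethoxyphenyl)ethan-1-one; 6 ethyl 2,2-diethoxyacetate
Product: 9 5,6,7,8-tetramethoxy-4-oxo-4H-chromene-2-carbaldehyde, via diketone acetal 7 (not isolated), via chromone diethyl acetal 8 (not isolated)
Conditions: NaH (3 equiv), THF, 0 °C → reflux; then AcOH, conc. aq. HCl, 80 °C
Reagents that add atoms: water, O (aldehyde oxygen)
Why: Crossed Claisen condensation of the acetophenone dianion with an ester that does not self-condense, acid-catalysed cyclodehydration of the 1,3-diketone to the 4-pyranone ring C, and acetal hydrolysis make up the classical chromone synthesis, here run with an ester that brings C2 in at the aldehyde oxidation level.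

Step 4
Reactants: 9 5,6,7,8-tetramethoxy-4-oxo-4H-chromene-2-carbaldehyde
Product: 10 5-hydroxy-6,7,8-trimethoxy-4-oxo-4H-chromene-2-carbaldehyde
Conditions: BCl3 (2.5 equiv), CH2Cl2, −78 → 0 °C; aq. work-up
Reagents that add atoms: none
Why: Chelation-controlled ether cleavage, in which BCl3 bridges the C4 carbonyl and the peri 5-methoxy oxygen and chloride removes only that methyl group, is well established for 5-methoxychromones and for methoxy groups ortho to aldehydes, so the aldehyde and the other three ethers should survive at low temperature.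

Step 5
Reactants: 10 5-hydroxy-6,7,8-trimethoxy-4-oxo-4H-chromene-2-carbaldehyde
Product: 11 2-ethynyl-5-hydroxy-6,7,8-trimethoxy-4H-chromen-4-one
Conditions: dimethyl (1-diazo-2-oxopropyl)phosphonate, K2CO3 (3 equiv), MeOH, 0 °C → rt; aq. NH4Cl work-up
Reagents that add atoms: dimethyl (1-diazo-2-oxopropyl)phosphonate, COP(=O)(OC)C(=[N+]=[N-])C(C)=O
Why: Seyferth–Gilbert homologation in its Ohira–Bestmann form converts a non-enolisable aldehyde into the terminal alkyne under mild carbonate conditions, under which the 5-hydroxyl sits as the phenoxide and lowers the electrophilicity of the pyranone and of the new enynone towards methanol.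

Step 6
Reactants: 11 2-ethynyl-5-hydroxy-6,7,8-trimethoxy-4H-chromen-4-one
Product: 12 5-hydroxy-6,7,8-trimethoxy-2-[1-(tributylstannyl)ethenyl]-4H-chromen-4-one
Conditions: Bu3SnH (slow addition), PdCl2(PPh3)2 (2 mol %), THF, 0 °C
Reagents that add atoms: tributyltin hydride, CCCC[SnH](CCCC)CCCC
Why: Palladium-catalysed syn-hydrostannation of a terminal alkyne whose internal carbon is conjugated to an electron-poor π system delivers hydrogen to the electrophilic terminal carbon and tin to the internal one, as with alkynoates and conjugated enynes, and the chelated phenol is inert to the tin hydride.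

Step 7
Reactants: 13 dimethyl squarate
Product: 14 4-hydroxy-2,3-dimethoxycyclobut-2-en-1-one (racemic)
Conditions: LiAlH(O-t-Bu)3, THF, −78 °C; pH 7 buffer quench
Reagents that add atoms: none
Why: The bulky alkoxyaluminium hydride should add once to one of the two equivalent ketone carbonyls (1,2-reduction) and stop at the alkoxide, giving the racemic hydroxycyclobutenone, which is kept cold and free of acid.

Step 8
Reactants: 14 4-hydroxy-2,3-dimethoxycyclobut-2-en-1-one
Product: 15 4-chloro-2,3-dimethoxycyclobut-2-en-1-one (racemic)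
Conditions: NCS, Me2S, CH2Cl2, −20 → 0 °C
Reagents that add atoms: N-chlorosuccinimide, O=C1CCC(=O)N1Cl
Why: Corey–Kim chlorination activates the allylic, ketone-adjacent alcohol on sulfur and replaces it by chloride under neutral, non-aqueous conditions, which avoids the acid-induced loss of methanol typical of such alcohols, and the conjugated 4-chloro isomer is the thermodynamically favoured allylic chloride.

Step 9
Reactants: 12 5-hydroxy-6,7,8-trimethoxy-2-[1-(tributylstannyl)ethenyl]-4H-chromen-4-one; 15 4-chloro-2,3-dimethoxycyclobut-2-en-1-one (freshly made, slight excess)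
Product: 16 4-[1-(5-hydroxy-6,7,8-trimethoxy-4-oxo-4H-chromen-2-yl)ethenyl]-2,3-dimethoxycyclobut-2-en-1-one (racemic)
Conditions: PdCl2(PhCN)2 (5 mol %), P(2-furyl)3 (10 mol %), dioxane, 50 °C
Reagents that add atoms: none
Why: Stille coupling of a 4-chlorocyclobutenone, whose allylic ketone-adjacent C–Cl bond adds readily to zerovalent palladium, with an alkenylstannane is a known pairing; the weakly donating furylphosphine speeds transmetalation of the hindered 1,1-disubstituted alkenyltin, the new bond forms at the carbon that bore chlorine, and any ring expansion that begins at this temperature only anticipates step 10.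

Step 10
Reactants: 16 4-[1-(5-hydroxy-6,7,8-trimethoxy-4-oxo-4H-chromen-2-yl)ethenyl]-2,3-dimethoxycyclobut-2-en-1-one
Product: 19 Gardenin C (5,3'-dihydroxy-6,7,8,4',5'-pentamethoxyflavone), via dienylketene 17 (not isolated), via cyclohexadienone 18 (not isolated)
Conditions: toluene (0.01 M), 100 °C, argon
Reagents that add atoms: none
Why: Heating cleaves the C1–C4 bond of the cyclobutenone by a reversible conrotatory 4π electrocyclic opening to dienylketene 17. Only the isomer in which the 1-(chromonyl)vinyl group has turned inward can go on, by thermal disrotatory 6π electrocyclisation that closes the six-membered carbocycle between the vinyl CH2 terminus and the ketene carbon (the C2'–C3' bond); the outward isomer recloses to 16, so all material should drain through this channel. Tautomerisation of cyclohexadienone 18 then gives ring B as the free phenol. The closest known reaction type is the thermal ring expansion of 4-alkenylcyclobut-2-enones, made from 4-chlorocyclobutenones and alkenylstannanes, to substituted phenols. No stereocentre is created and the only one in 16 is destroyed; the regiochemistry (3'-OH beside 4'-OMe and 5'-OMe, CH at C2' and C6') is fixed by connectivity, because the ketene carbon, the two methoxy-bearing carbons and the ring CH are already contiguous in 16. The selectivity needed is cyclisation in preference to capture of the ketene by a phenol, which the intramolecular 6π process, high dilution and the chelated, poorly nucleophilic 5-OH should secure.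

**Compound list**

1 | 1,2,3,4-tetramethoxybenzene | COc1ccc(OC)c(OC)c1OC | starting material
2 | (2,3,4,5-tetramethoxyphenyl)lithium | [Li]c1cc(OC)c(OC)c(OC)c1OC | intermediate (not isolated)
3 | dimethyl (2,3,4,5-tetramethoxyphenyl)boronate | COB(OC)c1cc(OC)c(OC)c(OC)c1OC | intermediate (not isolated)
4 | 2,3,4,5-tetramethoxyphenol | COc1cc(O)c(OC)c(OC)c1OC | intermediate
5 | 1-(2-hydroxy-3,4,5,6-tetramethoxyphenyl)ethan-1-one | CC(=O)c1c(O)c(OC)c(OC)c(OC)c1OC | intermediate
6 | ethyl 2,2-diethoxyacetate | CCOC(=O)C(OCC)OCC | starting material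
7 | 4,4-diethoxy-1-(2-hydroxy-3,4,5,6-tetramethoxyphenyl)butane-1,3-dione | CCOC(OCC)C(=O)CC(=O)c1c(O)c(OC)c(OC)c(OC)c1OC | intermediate (not isolated)
8 | 2-(diethoxymethyl)-5,6,7,8-tetramethoxy-4H-chromen-4-one | CCOC(OCC)c1cc(=O)c2c(OC)c(OC)c(OC)c(OC)c2o1 | intermediate (not isolated)
9 | 5,6,7,8-tetramethoxy-4-oxo-4H-chromene-2-carbaldehyde | O=Cc1cc(=O)c2c(OC)c(OC)c(OC)c(OC)c2o1 | intermediate
10 | 5-hydroxy-6,7,8-trimethoxy-4-oxo-4H-chromene-2-carbaldehyde | O=Cc1cc(=O)c2c(O)c(OC)c(OC)c(OC)c2o1 | intermediate
11 | 2-ethynyl-5-hydroxy-6,7,8-trimethoxy-4H-chromen-4-one | C#Cc1cc(=O)c2c(O)c(OC)c(OC)c(OC)c2o1 | intermediate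
12 | 5-hydroxy-6,7,8-trimethoxy-2-[1-(tributylstannyl)ethenyl]-4H-chromen-4-one | C=C(c1cc(=O)c2c(O)c(OC)c(OC)c(OC)c2o1)[Sn](CCCC)(CCCC)CCCC | intermediate
13 | dimethyl squarate (3,4-dimethoxycyclobut-3-ene-1,2-dione) | COC1=C(OC)C(=O)C1=O | starting material
14 | 4-hydroxy-2,3-dimethoxycyclobut-2-en-1-one (racemic) | COC1=C(OC)C(O)C1=O | intermediate
15 | 4-chloro-2,3-dimethoxycyclobut-2-en-1-one (racemic) | COC1=C(OC)C(Cl)C1=O | intermediate
16 | 4-[1-(5-hydroxy-6,7,8-trimethoxy-4-oxo-4H-chromen-2-yl)ethenyl]-2,3-dimethoxycyclobut-2-en-1-one (racemic) | COC1=C(OC)C(C(=C)c2cc(=O)c3c(O)c(OC)c(OC)c(OC)c3o2)C1=O | intermediate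
17 | (3E)-5-(5-hydroxy-6,7,8-trimethoxy-4-oxo-4H-chromen-2-yl)-2,3-dimethoxyhexa-1,3,5-trien-1-one (ketene carbon and C5 cis across C3=C4) | O=C=C(OC)/C(OC)=C\C(=C)c1cc(=O)c2c(O)c(OC)c(OC)c(OC)c2o1 | intermediate (not isolated)
18 | 5-(5-hydroxy-6,7,8-trimethoxy-4-oxo-4H-chromen-2-yl)-2,3-dimethoxycyclohexa-2,4-dien-1-one | COC1=C(OC)C(=O)CC(c2cc(=O)c3c(O)c(OC)c(OC)c(OC)c3o2)=C1 | intermediate (not isolated)
19 | Gardenin C | COc1cc(-c2cc(=O)c3c(O)c(OC)c(OC)c(OC)c3o2)cc(O)c1OC | target

**Count**

Total steps: 10. Longest linear sequence: 8 steps (1 → 4 → 5 → 9 → 10 → 11 → 12 → 16 → 19). The squarate branch (13 → 14 → 15) is 2 steps and joins at step 9.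

**Steps most likely to fail**

1. Step 8. The activated alcohol, or the chloride once formed, may ionise towards a methoxy-stabilised cyclobutenyl cation and lose a methyl group from an enol ether oxygen, or the chloride may decompose on handling. The fallback sets out from 14 and avoids any free halide. Acetylation (Ac2O, pyridine, DMAP, CH2Cl2, 0 °C) should give the stable ester 2,3-dimethoxy-4-oxocyclobut-2-en-1-yl acetate F1. F1 is then ionised only on the metal, by coupling with stannane 12 under the allylic acetate variant of the Stille reaction (Pd2(dba)3, P(2-furyl)3, LiCl, DMF, 50 °C). This comes back to the route at 16.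

2. Step 9. Transmetalation from the hindered, electron-poor 1,1-disubstituted alkenyltin may be too slow, so that the palladium-bound cyclobutenyl unit decays, the stannane suffers protodestannylation, or bond formation loses its preference for C4. The fallback sets out from 12 and moves the alkenyl group to zinc:
   - Iododestannylation (I2, CH2Cl2, 0 °C) should give 5-hydroxy-2-(1-iodoethenyl)-6,7,8-trimethoxy-4H-chromen-4-one F2.
   - The phenol is capped as its sodium salt (NaH, 1 equiv, THF, 0 °C), and zinc insertion (Zn dust, LiCl, THF, 25–40 °C) should give sodium 2-[1-(iodozincio)ethenyl]-6,7,8-trimethoxy-4-oxo-4H-chromen-5-olate F3.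
   - Negishi coupling of F3 with chloride 15 (Pd2(dba)3, P(2-furyl)3, THF, 25 °C; aq. NH4Cl work-up) comes back to the route at 16.

3. Step 6. Regiocontrol in the hydrostannation may be incomplete, with tin delivered to the terminal carbon. The fallback fixes the position of tin through a ketone; it sets out from 5 and replaces steps 3 to 6:
   - Claisen condensation of 5 with ethyl 2,2-diethoxypropanoate (NaH, THF, reflux) should give 4,4-diethoxy-1-(2-hydroxy-3,4,5,6-tetramethoxyphenyl)pentane-1,3-dione F4.
   - In AcOH/conc. aq. HCl at 80 °C, F4 should cyclise to 2-(1,1-diethoxyethyl)-5,6,7,8-tetramethoxy-4H-chromen-4-one F5 and hydrolyse to 2-acetyl-5,6,7,8-tetramethoxy-4H-chromen-4-one F6.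
   - Enolisation of the methyl ketone and O-sulfonylation (KN(SiMe3)2, THF, −78 °C; PhNTf2) should give 1-(5,6,7,8-tetramethoxy-4-oxo-4H-chromen-2-yl)ethenyl trifluoromethanesulfonate F7.
   - BCl3 (CH2Cl2, −78 → 0 °C) should cleave the 5-O-methyl group to give 1-(5-hydroxy-6,7,8-trimethoxy-4-oxo-4H-chromen-2-yl)ethenyl trifluoromethanesulfonate F8.
   - Palladium-catalysed stannylation of the enol triflate ((Bu3Sn)2, Pd(PPh3)4, LiCl, THF, 60 °C) comes back to the route at 12.

**Further compounds**

F1 | step 8 | 2,3-dimethoxy-4-oxocyclobut-2-en-1-yl acetate (racemic) | CC(=O)OC1C(OC)=C(OC)C1=O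
F2 | step 9 | 5-hydroxy-2-(1-iodoethenyl)-6,7,8-trimethoxy-4H-chromen-4-one | C=C(I)c1cc(=O)c2c(O)c(OC)c(OC)c(OC)c2o1
F3 | step 9 | sodium 2-[1-(iodozincio)ethenyl]-6,7,8-trimethoxy-4-oxo-4H-chromen-5-olate | C=C([Zn]I)c1cc(=O)c2c([O-])c(OC)c(OC)c(OC)c2o1.[Na+]
F4 | step 6 | 4,4-diethoxy-1-(2-hydroxy-3,4,5,6-tetramethoxyphenyl)pentane-1,3-dione | CCOC(C)(OCC)C(=O)CC(=O)c1c(O)c(OC)c(OC)c(OC)c1OC
F5 | step 6 | 2-(1,1-diethoxyethyl)-5,6,7,8-tetramethoxy-4H-chromen-4-one | CCOC(C)(OCC)c1cc(=O)c2c(OC)c(OC)c(OC)c(OC)c2o1
F6 | step 6 | 2-acetyl-5,6,7,8-tetramethoxy-4H-chromen-4-one | CC(=O)c1cc(=O)c2c(OC)c(OC)c(OC)c(OC)c2o1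
F7 | step 6 | 1-(5,6,7,8-tetramethoxy-4-oxo-4H-chromen-2-yl)ethenyl trifluoromethanesulfonate | C=C(OS(=O)(=O)C(F)(F)F)c1cc(=O)c2c(OC)c(OC)c(OC)c(OC)c2o1
F8 | step 6 | 1-(5-hydroxy-6,7,8-trimethoxy-4-oxo-4H-chromen-2-yl)ethenyl trifluoromethanesulfonate | C=C(OS(=O)(=O)C(F)(F)F)c1cc(=O)c2c(O)c(OC)c(OC)c(OC)c2o1
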